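Assumption: the target has no stereocentre and no stable atropisomer, so it is achiral and needs no stereocontrol. Both starting materials are catalogue compounds (methyl 2,4-dihydroxy-3,6-dimethylbenzoate is the bulk fragrance chemical atraric acid); the route is a paper design and has not been run.

**Retrosynthetic overview**
- Last step: remove both aryl chlorines to reach atranorin; its only two aromatic C–H positions are chlorinated together.
- Atranorin comes from its ring-B di-O-methyl ether by chelation-controlled BCl3 demethylation.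
- Key disconnection: the ring-B C(aryl)–C(=O) bond of the depside is cut into an aryl iodide (electrophilic carbon) and an aryloxycarbonyl anion ⁻C(=O)OAr, a reversed-polarity d1 carboxyl synthon. It is delivered as CO plus the atraric acid phenoxide on palladium, so the C–C bond and the depside C–O bond form in one convergent step.
- The aryl iodide comes from 2,6-dimethoxy-4-methylbenzaldehyde by iodination.
- No ring is formed: both benzene rings are bought intact.

**Route**

Step 1
Reactants: 1 2,6-dimethoxy-4-methylbenzaldehyde
Product: 2 3-iodo-2,6-dimethoxy-4-methylbenzaldehyde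
Conditions: NIS (1.05 equiv), TFA (0.3 equiv), MeCN, rt
Reagents that add atoms: N-iodosuccinimide, O=C1CCC(=O)N1I
Why: Electrophilic aromatic iodination; C3 is ortho to one OMe, para to the other and meta to CHO, and one equivalent of NIS stops at the mono-iodide because the product is more hindered and less activated.

Step 2
Reactants: 2 3-iodo-2,6-dimethoxy-4-methylbenzaldehyde; 3 methyl 2,4-dihydroxy-3,6-dimethylbenzoate (atraric acid, 1.5 equiv)
Product: 4 3-hydroxy-4-(methoxycarbonyl)-2,5-dimethylphenyl 3-formyl-2,4-dimethoxy-6-methylbenzoate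
Conditions: CO (5 bar), Pd(OAc)2 (5 mol%), Xantphos (7 mol%), Et3N (3 equiv), DMAP (20 mol%), 4 Å MS, toluene, 100 °C
Reagents that add atoms: carbon monoxide, [C-]#[O+]
Why: Pd-catalysed aryloxycarbonylation (carbonylative esterification), in which CO on palladium together with the 4-phenoxide of 3 serves as an aryloxycarbonyl-anion (d1 carboxyl-anion) equivalent that is joined to the electrophilic C–I carbon of 2; the ester-chelated 2-OH of 3 is unreactive, so only the 4-OH is acylated, and DMAP relays the hindered aroyl group.

Step 3
Reactants: 4 3-hydroxy-4-(methoxycarbonyl)-2,5-dimethylphenyl 3-formyl-2,4-dimethoxy-6-methylbenzoate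
Product: 6 atranorin [3-hydroxy-4-(methoxycarbonyl)-2,5-dimethylphenyl 3-formyl-2,4-dihydroxy-6-methylbenzoate], via bis(dichloroboryl) ether 5 (not isolated)
Conditions: BCl3 (1 M in CH2Cl2, 3.5 equiv), CH2Cl2, −78 → 0 °C; then H2O
Reagents that add atoms: none
Why: Chelation-controlled Lewis-acid ether cleavage, in which BCl3 bridges the depside C=O/2-OMe pair and the CHO/4-OMe pair, chloride removes each methyl as MeCl to give the O–BCl2 chelates 5 that water hydrolyses, while the methyl ester and the aryl ester survive at or below 0 °C.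

Step 4
Reactants: 6 atranorin
Product: 7 2-chloro-5-hydroxy-4-(methoxycarbonyl)-3,6-dimethylphenyl 5-chloro-3-formyl-2,4-dihydroxy-6-methylbenzoate (target)
Conditions: SO2Cl2 (2.3 equiv), CH2Cl2/Et2O, 0 °C → rt, dark
Reagents that add atoms: sulfuryl chloride, O=S(=O)(Cl)Cl
Why: Double electrophilic aromatic chlorination; the molecule has only two aromatic C–H positions, one ortho/para to the two ring-B phenols and one para to the ring-A phenol, so the regiochemistry is fixed and ionic conditions leave the aldehyde and esters untouched.

**Compound list**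
1 | 2,6-dimethoxy-4-methylbenzaldehyde | COc1cc(C)cc(OC)c1C=O | starting material
2 | 3-iodo-2,6-dimethoxy-4-methylbenzaldehyde | COc1cc(C)c(I)c(OC)c1C=O | intermediate
3 | methyl 2,4-dihydroxy-3,6-dimethylbenzoate (atraric acid) | COC(=O)c1c(C)cc(O)c(C)c1O | starting material
4 | 3-hydroxy-4-(methoxycarbonyl)-2,5-dimethylphenyl 3-formyl-2,4-dimethoxy-6-methylbenzoate | COC(=O)c1c(C)cc(OC(=O)c2c(C)cc(OC)c(C=O)c2OC)c(C)c1O | intermediate
5 | bis(dichloroboryl) ether of atranorin (both ring-B phenol oxygens carry BCl2, each chelated to the neighbouring C=O; ring-A phenol drawn free) | COC(=O)c1c(C)cc(OC(=O)c2c(C)cc(OB(Cl)Cl)c(C=O)c2OB(Cl)Cl)c(C)c1O | intermediate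
6 | atranorin, 3-hydroxy-4-(methoxycarbonyl)-2,5-dimethylphenyl 3-formyl-2,4-dihydroxy-6-methylbenzoate | COC(=O)c1c(C)cc(OC(=O)c2c(C)cc(O)c(C=O)c2O)c(C)c1O | intermediate
7 | 2-chloro-5-hydroxy-4-(methoxycarbonyl)-3,6-dimethylphenyl 5-chloro-3-formyl-2,4-dihydroxy-6-methylbenzoate | COC(=O)c1c(C)c(Cl)c(OC(=O)c2c(C)c(Cl)c(O)c(C=O)c2O)c(C)c1O | target

**Totals**
Total step count: 4. Longest linear sequence: 4 (1 → 2 → 4 → 6 → 7).

**Three steps most likely to fail, with fallbacks**

Step 2 (key carbonylative union). The aroyl-palladium species from a 2,6-disubstituted iodide may be captured slowly by the phenol, and hydrodeiodination may compete. The fallback separates the C–C and C–O events and sets out from 2. Pd-catalysed hydroxycarbonylation of 2 (CO, H2O, Pd(OAc)2/Xantphos, Et3N, dioxane, 90 °C) gives 3-formyl-2,4-dimethoxy-6-methylbenzoic acid F1. This acid is condensed with 3 through its mixed trifluoroacetic anhydride/acylium ion (TFAA, toluene, rt), the classical depside esterification, which suits 2,6-disubstituted acids well. The fallback comes back to the route at 4.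

Step 4 (late double chlorination). Ring A may react incompletely, or over-chlorination and aldehyde damage may occur. The fallback places both chlorines before the coupling and sets out from 1 and 3. Compound 1 with NCS (cat. TFA, MeCN) gives 3-chloro-2,6-dimethoxy-4-methylbenzaldehyde F3, and NIS/TfOH then gives 3-chloro-5-iodo-2,6-dimethoxy-4-methylbenzaldehyde F4. Separately, 3 with SO2Cl2 (Et2O, 0 °C) gives methyl 5-chloro-2,4-dihydroxy-3,6-dimethylbenzoate F5. Aryloxycarbonylation of F4 with F5 under the step 2 conditions gives 2-chloro-5-hydroxy-4-(methoxycarbonyl)-3,6-dimethylphenyl 5-chloro-3-formyl-2,4-dimethoxy-6-methylbenzoate F6. BCl3 demethylation of F6 comes back to the route at 7.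

Step 3 (demethylation). The second methyl ether may resist BCl3, or the depside may be cleaved. The fallback removes the methyl groups before any ester exists and sets out from 2. BBr3 (CH2Cl2, −78 °C → rt) converts 2 into 2,6-dihydroxy-3-iodo-4-methylbenzaldehyde F2, whose two phenols are hydrogen-bonded to the aldehyde and are poor nucleophiles. Aryloxycarbonylation of F2 with 3 (3 equiv, same catalyst system) gives the free depside directly and comes back to the route at 6.

**Further compounds**
F1 | step 2 | 3-formyl-2,4-dimethoxy-6-methylbenzoic acid | COc1cc(C)c(C(=O)O)c(OC)c1C=O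
F2 | step 3 | 2,6-dihydroxy-3-iodo-4-methylbenzaldehyde | Cc1cc(O)c(C=O)c(O)c1I
F3 | step 4 | 3-chloro-2,6-dimethoxy-4-methylbenzaldehyde | COc1cc(C)c(Cl)c(OC)c1C=O
F4 | step 4 | 3-chloro-5-iodo-2,6-dimethoxy-4-methylbenzaldehyde | COc1c(I)c(C)c(Cl)c(OC)c1C=O
F5 | step 4 | methyl 5-chloro-2,4-dihydroxy-3,6-dimethylbenzoate | COC(=O)c1c(C)c(Cl)c(O)c(C)c1O
F6 | step 4 | 2-chloro-5-hydroxy-4-(methoxycarbonyl)-3,6-dimethylphenyl 5-chloro-3-formyl-2,4-dimethoxy-6-methylbenzoate | COC(=O)c1c(C)c(Cl)c(OC(=O)c2c(C)c(Cl)c(OC)c(C=O)c2OC)c(C)c1O
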